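**Retrosynthetic overview**
- Ring labels: A = ring with OH para to its ether oxygen, B = para-phenylene, C = ring with OH ortho to its ether oxygen, D = meta-phenylene. All four benzene rings are bought; the only ring formed is the 18-membered macrocycle, closed in the second-to-last step.
- Target ⇐ double O-demethylation ⇐ macrocyclic dimethyl ether ⇐ ring-closing C–O bond (ring-A phenol oxygen to ring-D C–Cl) of an open-chain chloro phenol (key step, Pd-catalysed macro-etherification).
- Open-chain chloro phenol ⇐ A–CH2CH2–B bond by hydroboration/B-alkyl Suzuki coupling of a ring-B styrene with 2-bromo-4-methoxyphenol.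
- Ring-B styrene ⇐ B–O–C diaryl ether by Chan–Lam coupling of (4-ethenylphenyl)boronic acid with the C/D bibenzyl phenol.
- C/D bibenzyl phenol ⇐ C–CH2CH2–D bond by hydroboration/B-alkyl Suzuki coupling of 3-chlorostyrene with 5-bromo-2-methoxyphenol.

Assumption: the SMILES carries no stereodescriptor and the compound has no stereocentre; the macrocycle is taken as conformationally mobile, so the target is a single achiral compound and no stereocontrol is needed.

**Route**

Step 1
Reactants: 1 3-chlorostyrene; 2 5-bromo-2-methoxyphenol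
Product: 4 5-[2-(3-chlorophenyl)ethyl]-2-methoxyphenol, via B-(3-chlorophenethyl)-9-BBN 3 (not isolated)
Conditions: (i) 1 (1.5 equiv), 9-BBN (1.4 equiv), THF, 0 °C → rt; (ii) 2 (1.0 equiv), Pd(dppf)Cl2·CH2Cl2 (5 mol%), 3 M aq K3PO4 (4 equiv), THF/DMF, 65 °C
Reagents that add atoms: 9-BBN (9-borabicyclo[3.3.1]nonane), B1C2CCCC1CCC2 (its boron and carbons sit in 3 only; 4 keeps one hydrogen from it)
Why: Anti-Markovnikov hydroboration puts boron on the terminal carbon of the styrene and B-alkyl Suzuki–Miyaura coupling of the alkylborane with the aryl bromide forms the ArCH2CH2Ar bond directly, while Pd/dppf does not insert into the unactivated C–Cl bond at 65 °C; no stereocentre is formed.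

Step 2
Reactants: 4 5-[2-(3-chlorophenyl)ethyl]-2-methoxyphenol; 5 (4-ethenylphenyl)boronic acid
Product: 6 4-[2-(3-chlorophenyl)ethyl]-2-(4-ethenylphenoxy)-1-methoxybenzene
Conditions: 5 (2.0 equiv), Cu(OAc)2 (1.0 equiv), pyridine (5 equiv), 4 Å MS, CH2Cl2, O2 (1 atm), rt, 48 h
Reagents that add atoms: none
Why: Chan–Lam (Chan–Evans–Lam) oxidative O-arylation, in which the arylboronic acid transmetalates to Cu(II), the phenoxide binds, and C–O reductive elimination from Cu(III) occurs at room temperature with O2 returning Cu(I) to Cu(II), so the aryl chloride and the vinyl group are untouched.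

Step 3
Reactants: 6 4-[2-(3-chlorophenyl)ethyl]-2-(4-ethenylphenoxy)-1-methoxybenzene; 7 2-bromo-4-methoxyphenol
Product: 9 2-[2-(4-{5-[2-(3-chlorophenyl)ethyl]-2-methoxyphenoxy}phenyl)ethyl]-4-methoxyphenol, via B-alkyl-9-BBN 8 (not isolated)
Conditions: (i) 9-BBN (1.2 equiv), THF, 0 °C → rt; (ii) 7 (1.3 equiv), Pd(dppf)Cl2·CH2Cl2 (8 mol%), 3 M aq K3PO4 (4 equiv), THF/DMF, 70 °C
Reagents that add atoms: 9-BBN (9-borabicyclo[3.3.1]nonane), B1C2CCCC1CCC2 (its boron and carbons sit in 8 only; 9 keeps one hydrogen from it)
Why: Terminal hydroboration of the styrene followed by B-alkyl Suzuki–Miyaura coupling with the ortho-bromophenol (as its phenoxide) installs the A–CH2CH2–B bridge with the free ring-A phenol already in place, and the ring-D chloride again survives Pd/dppf.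

Step 4
Reactants: 9 2-[2-(4-{5-[2-(3-chlorophenyl)ethyl]-2-methoxyphenoxy}phenyl)ethyl]-4-methoxyphenol
Product: 10 macrocyclic di-O-methyl ether of the target (18-membered ring A–CH2CH2–B–O–C–CH2CH2–D–O–A)
Conditions: [Pd(cinnamyl)Cl]2 (5 mol%), Me4tBuXPhos (12 mol%), K3PO4 (3 equiv), toluene, 100 °C, syringe-pump addition of 9 over 16 h, final 2 mM
Reagents that add atoms: none
Why: Proposed new method: Pd-catalysed diaryl ether formation is used here as an 18-membered ring closure onto an unactivated aryl chloride, which to my knowledge has not been shown; L·Pd(0) adds oxidatively to the only C–Cl bond, the ortho-alkyl, electron-rich phenoxide (released sparingly from solid K3PO4 in toluene) replaces chloride on Pd, and the bulky di-tert-butyl biarylphosphine drives C–O reductive elimination, while slow addition and activation of the electrophile only on the catalyst hold back oligomers; the closest known reaction types are the intermolecular Pd-catalysed coupling of aryl chlorides with phenols and the Cu-mediated intramolecular Ullmann macrocyclisation.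

Step 5
Reactants: 10 macrocyclic di-O-methyl ether of the target
Product: 12 target macrocycle (ring-A OH para to the D–O–A oxygen; ring-C OH ortho to the B–O–C oxygen), via bis(dibromoboryl) ether 11 (not isolated)
Conditions: BBr3 (6 equiv), CH2Cl2, −78 °C → rt, 6 h; then ice-water
Reagents that add atoms: boron tribromide, BrB(Br)Br (its B and Br sit in 11 only; 12 keeps none of its atoms)
Why: Lewis-acid aryl methyl ether cleavage, in which BBr3 binds each methoxy oxygen, bromide removes the methyl group by SN2 to give the aryl dibromoborate, and water hydrolyses it to the phenol, while the two diaryl ether bonds are inert.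

**Compound list**
1 | 3-chlorostyrene (1-chloro-3-ethenylbenzene) | C=Cc1cccc(Cl)c1 | starting material
2 | 5-bromo-2-methoxyphenol | COc1ccc(Br)cc1O | starting material
3 | 9-[2-(3-chlorophenyl)ethyl]-9-borabicyclo[3.3.1]nonane | Clc1cccc(CCB2C3CCCC2CCC3)c1 | intermediate
4 | 5-[2-(3-chlorophenyl)ethyl]-2-methoxyphenol | COc1ccc(CCc2cccc(Cl)c2)cc1O | intermediate
5 | (4-ethenylphenyl)boronic acid | C=Cc1ccc(B(O)O)cc1 | starting material
6 | 4-[2-(3-chlorophenyl)ethyl]-2-(4-ethenylphenoxy)-1-methoxybenzene | COc1ccc(CCc2cccc(Cl)c2)cc1Oc1ccc(C=C)cc1 | intermediate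
7 | 2-bromo-4-methoxyphenol | COc1ccc(O)c(Br)c1 | starting material
8 | 9-(2-{4-[5-(2-(3-chlorophenyl)ethyl)-2-methoxyphenoxy]phenyl}ethyl)-9-borabicyclo[3.3.1]nonane | COc1ccc(CCc2cccc(Cl)c2)cc1Oc1ccc(CCB2C3CCCC2CCC3)cc1 | intermediate
9 | 2-[2-(4-{5-[2-(3-chlorophenyl)ethyl]-2-methoxyphenoxy}phenyl)ethyl]-4-methoxyphenol | COc1ccc(O)c(CCc2ccc(Oc3cc(CCc4cccc(Cl)c4)ccc3OC)cc2)c1 | intermediate
10 | macrocyclic di-O-methyl ether of the target (OMe on ring A para to the D–O–A oxygen, OMe on ring C ortho to the B–O–C oxygen) | COc1ccc2c(c1)CCc1ccc(cc1)Oc1cc(ccc1OC)CCc1cccc(c1)O2 | intermediate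
11 | bis(dibromoboryl) ether of the target (both phenol oxygens as O–BBr2) | BrB(Br)Oc1ccc2c(c1)CCc1ccc(cc1)Oc1cc(ccc1OB(Br)Br)CCc1cccc(c1)O2 | intermediate
12 | CNP0135015.0, macrocyclic bis(bibenzyl) diphenol | Oc1ccc2c(c1)CCc1ccc(cc1)Oc1cc(ccc1O)CCc1cccc(c1)O2 | target

**Step count and risks**
Total steps: 5 (each one-pot hydroboration/coupling counted as one step). Longest linear sequence: 5.

The three steps most likely to fail:

Step 4 (the proposed new macro-etherification) is the main risk: oligomerisation, hydrodechlorination or slow turnover at high dilution could dominate. The fallback uses known chemistry and sets out from 9. The aryl chloride is borylated with tetrahydroxydiboron (XPhos Pd G2, XPhos, KOAc, EtOH, 80 °C; Miyaura-type borylation of aryl chlorides) to give the seco boronic acid [3-(2-{3-[4-(2-(2-hydroxy-5-methoxyphenyl)ethyl)phenoxy]-4-methoxyphenyl}ethyl)phenyl]boronic acid F1. The ring is then closed by intramolecular Chan–Lam O-arylation (Cu(OAc)2, Et3N, 4 Å MS, CH2Cl2, air, rt, 1 mM), which comes back to the route at 10.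

Step 2 (Chan–Lam coupling with a vinyl-bearing boronic acid and an ortho-methoxy phenol) may give low conversion or boronic acid homocoupling and oxidation. The fallback sets out from 4 and replaces oxidative coupling by addition–elimination. SNAr with 4-fluorobenzaldehyde (K2CO3, DMF, 120 °C) gives 4-{5-[2-(3-chlorophenyl)ethyl]-2-methoxyphenoxy}benzaldehyde F2. Wittig methylenation (MePPh3Br, KOtBu, THF, 0 °C → rt) then comes back to the route at 6.

Step 3 (B-alkyl Suzuki coupling onto an electron-rich ortho-bromophenoxide) may stall at oxidative addition or lose the alkylborane to protodeboronation. The fallback sets out from 6 and forms the bond at sp2 carbon instead. A Mizoroki–Heck reaction of 6 with 7 (Pd(OAc)2, P(o-tol)3, Et3N, DMF, 100 °C) gives 2-[(E)-2-(4-{5-[2-(3-chlorophenyl)ethyl]-2-methoxyphenoxy}phenyl)ethenyl]-4-methoxyphenol F3. Diimide reduction of the stilbene (TsNHNH2, NaOAc, THF/H2O, reflux), which leaves the aryl chloride intact, comes back to the route at 9.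

**Further compounds**
F1 | step 4 | [3-(2-{3-[4-(2-(2-hydroxy-5-methoxyphenyl)ethyl)phenoxy]-4-methoxyphenyl}ethyl)phenyl]boronic acid | COc1ccc(O)c(CCc2ccc(Oc3cc(CCc4cccc(B(O)O)c4)ccc3OC)cc2)c1
F2 | step 2 | 4-{5-[2-(3-chlorophenyl)ethyl]-2-methoxyphenoxy}benzaldehyde | COc1ccc(CCc2cccc(Cl)c2)cc1Oc1ccc(C=O)cc1
F3 | step 3 | 2-[(E)-2-(4-{5-[2-(3-chlorophenyl)ethyl]-2-methoxyphenoxy}phenyl)ethenyl]-4-methoxyphenol | COc1ccc(O)c(/C=C/c2ccc(Oc3cc(CCc4cccc(Cl)c4)ccc3OC)cc2)c1
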